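**Retrosynthetic overview**

- The strategy rests on the C3–CH2 bond of the benzofuran. The CH2 carbon sits on ring C (the resorcinol ring that also carries the coumarin), whose oxygens at C2 and C4 are ortho and para to it, so this benzyl group can travel as a stabilised cation from the furan oxygen O1 to C3.
- Target 23 ⇐ protected benzofuran 21 ⇐ ortho-alkynylphenyl benzyl ether 20, by platinum-catalysed carboalkoxylation that forms O1–C2 and C3–CH2 and closes the furan ring last.
- 20 ⇐ Sonogashira coupling of aryl bromide 19 (ring B; ring A is the aryl group on benzofuran C2) with ring-A alkyne 9; 19 ⇐ Mitsunobu etherification of coumarin benzyl alcohol 16 with bromophenol 18.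
- 16 ⇐ Perkin-type condensation of salicylaldehyde 10 with arylacetic acid 13, which closes the pyranone ring of the coumarin first.
- Ring A, the coumarin benzo ring and ring C all come from bromo acetal 3 (from 5-bromo-2,4-dihydroxybenzaldehyde 1): γ-selective prenylboronate coupling gives 6 (→ 9 and 10), zinc enolate arylation gives 13.

Key step: step 15

Remark: the target has no stereocentre and no stereogenic double bond, so no step needs stereocontrol; (2-ethoxy-2-oxoethyl)zinc bromide is taken as a purchased or freshly made reagent.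

**Route**

Step 1
Reactants: 1 5-bromo-2,4-dihydroxybenzaldehyde
Product: 2 5-bromo-2,4-bis(methoxymethoxy)benzaldehyde
Conditions: MOMCl (3 equiv), i-Pr2NEt (4 equiv), CH2Cl2, 0 → 40 °C
Reagents that add atoms: chloromethyl methyl ether, COCCl
Why: O-alkylation of both phenols with the reactive α-chloro ether (Williamson type), where excess reagent and warming overcome the hydrogen bond of the ortho hydroxyl to the aldehyde.

Step 2
Reactants: 2 5-bromo-2,4-bis(methoxymethoxy)benzaldehyde
Product: 3 1-bromo-5-(dimethoxymethyl)-2,4-bis(methoxymethoxy)benzene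
Conditions: HC(OMe)3, PPTS (cat.), MeOH, rt
Reagents that add atoms: trimethyl orthoformate, COC(OC)OC
Why: Acid-catalysed acetalisation driven by the orthoformate masks the aldehyde, which would otherwise be attacked by the allylboronate of step 3 and the zinc enolate of step 8, while aryl MOM ethers should tolerate PPTS at room temperature.

Step 3
Reactants: 3 1-bromo-5-(dimethoxymethyl)-2,4-bis(methoxymethoxy)benzene; 4 prenylboronic acid pinacol ester
Product: 6 2,4-bis(methoxymethoxy)-5-(2-methylbut-3-en-2-yl)benzaldehyde, via dimethyl acetal 5 (not isolated)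
Conditions: Pd(OAc)2 (5 mol %), bulky dialkylbiarylphosphine chosen for γ-selectivity (10 mol %), K3PO4 (aq, 3 equiv), MeCN, 70 °C; then 1 M HCl, THF, 0 °C
Reagents that add atoms: water, O
Why: Suzuki–Miyaura coupling of an allylboronate in which transmetallation with allyl transposition puts palladium on the tertiary carbon and fast reductive elimination from that σ-allyl species gives the 1,1-dimethylallyl arene, after which brief dilute acid should hydrolyse the electron-rich aryl dimethyl acetal much faster than the aryl MOM ethers.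

Step 4
Reactants: 6 2,4-bis(methoxymethoxy)-5-(2-methylbut-3-en-2-yl)benzaldehyde
Product: 7 1-ethynyl-2,4-bis(methoxymethoxy)-5-(2-methylbut-3-en-2-yl)benzene
Conditions: Ohira–Bestmann reagent (1.5 equiv), K2CO3, MeOH, rt
Reagents that add atoms: dimethyl (1-diazo-2-oxopropyl)phosphonate, COP(=O)(OC)C(=[N+]=[N-])C(C)=O
Why: Ohira–Bestmann (Seyferth–Gilbert) homologation, in which the diazomethylphosphonate anion adds to the aldehyde and the alkylidene carbene formed after loss of phosphate and N2 rearranges to the terminal alkyne, under conditions to which MOM ethers and the vinyl group are inert.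

Step 5
Reactants: 7 1-ethynyl-2,4-bis(methoxymethoxy)-5-(2-methylbut-3-en-2-yl)benzene
Product: 8 4-ethynyl-6-(2-methylbut-3-en-2-yl)benzene-1,3-diol
Conditions: HCl (cat., 1.25 M in MeOH), MeOH, rt → 40 °C
Reagents that add atoms: none
Why: Acid-catalysed acetal exchange to methanol removes both MOM groups, and the monosubstituted vinyl group (which could only give a secondary cation) and the terminal alkyne should tolerate dilute acid.

Step 6
Reactants: 8 4-ethynyl-6-(2-methylbut-3-en-2-yl)benzene-1,3-diol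
Product: 9 4-ethynyl-6-(2-methylbut-3-en-2-yl)-1,3-phenylene bis(2,2-dimethylpropanoate)
Conditions: PivCl (2.5 equiv), Et3N, DMAP (cat.), CH2Cl2, 0 °C → rt
Reagents that add atoms: pivaloyl chloride, CC(C)(C)C(=O)Cl
Why: DMAP-catalysed acylation of both phenols, which turns the oxygen ortho to the alkyne into a hindered ester that can neither add to a metal-bound alkyne nor transfer a carbon group.

Step 7
Reactants: 6 2,4-bis(methoxymethoxy)-5-(2-methylbut-3-en-2-yl)benzaldehyde
Product: 10 2-hydroxy-4-(methoxymethoxy)-5-(2-methylbut-3-en-2-yl)benzaldehyde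
Conditions: MgBr2·OEt2 (1.5 equiv), Et2O–CH2Cl2, 0 °C → rt; then H2O
Reagents that add atoms: none
Why: Chelation-controlled ether cleavage, in which magnesium bridges the aldehyde oxygen and the ortho acetal oxygen and bromide takes the CH2OMe group, as known for ethers next to a carbonyl group, while the para MOM ether has no chelate and should stay.

Step 8
Reactants: 3 1-bromo-5-(dimethoxymethyl)-2,4-bis(methoxymethoxy)benzene
Product: 12 ethyl 2-[5-formyl-2,4-bis(methoxymethoxy)phenyl]acetate, via acetal ester 11 (not isolated)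
Conditions: BrZnCH2CO2Et (1.3 equiv), Pd(dba)2 (2 mol %), P(t-Bu)3 (2 mol %), THF, rt → 50 °C; then 1 M HCl, THF, 0 °C
Reagents that add atoms: (2-ethoxy-2-oxoethyl)zinc bromide, CCOC(=O)C[Zn]Br; water, O
Why: Negishi-type α-arylation of a Reformatsky zinc enolate on zerovalent palladium under neutral conditions that spare acetal and MOM ethers, followed by the same selective acetal hydrolysis as in step 3.

Step 9
Reactants: 12 ethyl 2-[5-formyl-2,4-bis(methoxymethoxy)phenyl]acetate
Product: 13 2-[5-formyl-2,4-bis(methoxymethoxy)phenyl]acetic acid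
Conditions: LiOH·H2O (1.2 equiv), THF–H2O, 0 °C → rt; then dilute HCl to pH 4 at 0 °C
Reagents that add atoms: lithium hydroxide, [Li+].[OH-]
Why: Ester saponification, which the non-enolisable aldehyde and the MOM ethers should survive when the acidification is cold and brief.

Step 10
Reactants: 13 2-[5-formyl-2,4-bis(methoxymethoxy)phenyl]acetic acid; 10 2-hydroxy-4-(methoxymethoxy)-5-(2-methylbut-3-en-2-yl)benzaldehyde
Product: 15 2,4-bis(methoxymethoxy)-5-[7-(methoxymethoxy)-6-(2-methylbut-3-en-2-yl)-2-oxo-2H-chromen-3-yl]benzaldehyde, via aryl ester 14 (not isolated)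
Conditions: DCC, DMAP (cat.), CH2Cl2, 0 °C → rt; then DBU, rt
Reagents that add atoms: none
Why: Perkin-type coumarin synthesis in two stages, Steglich esterification of the salicylaldehyde phenol and then base-induced intramolecular Knoevenagel condensation that closes the six-membered lactone, where ring closure onto the neighbouring formyl group should outrun attack on the remote, electron-rich formyl group of the acid part.

Step 11
Reactants: 15 2,4-bis(methoxymethoxy)-5-[7-(methoxymethoxy)-6-(2-methylbut-3-en-2-yl)-2-oxo-2H-chromen-3-yl]benzaldehyde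
Product: 16 3-[5-(hydroxymethyl)-2,4-bis(methoxymethoxy)phenyl]-7-(methoxymethoxy)-6-(2-methylbut-3-en-2-yl)-2H-chromen-2-one
Conditions: NaBH4, THF–MeOH, −10 °C
Reagents that add atoms: none
Why: Hydride reduction of the aryl aldehyde, which at low temperature is much faster than attack on the coumarin lactone or its C3–C4 double bond.

Step 12
Reactants: 17 4-bromoresorcinol
Product: 18 2-bromo-5-(methoxymethoxy)phenol
Conditions: NaH (2.2 equiv), DMF, 0 °C; MOMCl (1.0 equiv), −20 → 0 °C; then dilute HCl to pH 6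
Reagents that add atoms: chloromethyl methyl ether, COCCl
Why: Mono-alkylation of the dianion, which should take place at the more basic and unhindered oxygen para to bromine, with the regioisomer and bis-ether to be removed by chromatography.

Step 13
Reactants: 16 3-[5-(hydroxymethyl)-2,4-bis(methoxymethoxy)phenyl]-7-(methoxymethoxy)-6-(2-methylbut-3-en-2-yl)-2H-chromen-2-one; 18 2-bromo-5-(methoxymethoxy)phenol
Product: 19 3-[5-{[2-bromo-5-(methoxymethoxy)phenoxy]methyl}-2,4-bis(methoxymethoxy)phenyl]-7-(methoxymethoxy)-6-(2-methylbut-3-en-2-yl)-2H-chromen-2-one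
Conditions: PPh3, DIAD, THF, 0 °C → rt
Reagents that add atoms: none
Why: Mitsunobu etherification of a primary benzylic alcohol with an acidic ortho-bromophenol, under neutral conditions that spare the acid-labile dialkoxybenzyl ether product, the lactone and the MOM ethers.

Step 14
Reactants: 19 3-[5-{[2-bromo-5-(methoxymethoxy)phenoxy]methyl}-2,4-bis(methoxymethoxy)phenyl]-7-(methoxymethoxy)-6-(2-methylbut-3-en-2-yl)-2H-chromen-2-one; 9 4-ethynyl-6-(2-methylbut-3-en-2-yl)-1,3-phenylene bis(2,2-dimethylpropanoate)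
Product: 20 4-{[2-({2,4-bis(methoxymethoxy)-5-[7-(methoxymethoxy)-6-(2-methylbut-3-en-2-yl)-2-oxo-2H-chromen-3-yl]phenyl}methoxy)-4-(methoxymethoxy)phenyl]ethynyl}-6-(2-methylbut-3-en-2-yl)-1,3-phenylene bis(2,2-dimethylpropanoate)
Conditions: PdCl2(PhCN)2 (3 mol %), P(t-Bu)3·HBF4 (6 mol %), CuI (2 mol %), i-Pr2NH, dioxane, rt
Reagents that add atoms: none
Why: Sonogashira coupling in which the tri-tert-butylphosphine complex of zerovalent palladium inserts into the electron-rich aryl bromide at room temperature, so that pivalates, lactone, benzyl ether and vinyl groups stay untouched.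

Step 15
Reactants: 20 4-{[2-({2,4-bis(methoxymethoxy)-5-[7-(methoxymethoxy)-6-(2-methylbut-3-en-2-yl)-2-oxo-2H-chromen-3-yl]phenyl}methoxy)-4-(methoxymethoxy)phenyl]ethynyl}-6-(2-methylbut-3-en-2-yl)-1,3-phenylene bis(2,2-dimethylpropanoate)
Product: 21 4-[3-({2,4-bis(methoxymethoxy)-5-[7-(methoxymethoxy)-6-(2-methylbut-3-en-2-yl)-2-oxo-2H-chromen-3-yl]phenyl}methyl)-6-(methoxymethoxy)-1-benzofuran-2-yl]-6-(2-methylbut-3-en-2-yl)-1,3-phenylene bis(2,2-dimethylpropanoate)
Conditions: PtCl2 (10 mol %), CO (1 atm), toluene, 80 °C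
Reagents that add atoms: none
Why: PtCl2 (divalent platinum, made more electrophilic by CO) binds the diarylalkyne, and the ring-B ether oxygen adds anti to the metal at the alkyne carbon that carries ring A, which forms O1–C2 and closes the furan ring in a 5-endo-dig mode to give a 3-platinated benzofuran oxonium ion. The O–CH2 bond of this ion then ionises, because the departing benzyl cation has oxygen ortho and para to the cationic carbon, and the cation is captured within the ion pair by the carbon–platinum bond at C3, which forms the C3–CH2 bond and frees the catalyst. The closest known reaction is the platinum- or gold-catalysed carboalkoxylation of ortho-alkynylphenyl benzyl, allyl and α-alkoxyalkyl ethers with 1,3-shift of the carbon group. No stereocentre is formed. The step needs the ring-B ether oxygen to cyclise in preference to the ring-A ortho oxygen, which the pivalate on the latter secures, and benzyl transfer in preference to methoxymethyl transfer, which holds because the only acetal oxygen on ring B is para to the alkyne and cannot reach it. Capture at C3 in preference to loss of the cation should be helped by the non-polar solvent, which keeps the ion pair tight.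

Step 16
Reactants: 21 4-[3-({2,4-bis(methoxymethoxy)-5-[7-(methoxymethoxy)-6-(2-methylbut-3-en-2-yl)-2-oxo-2H-chromen-3-yl]phenyl}methyl)-6-(methoxymethoxy)-1-benzofuran-2-yl]-6-(2-methylbut-3-en-2-yl)-1,3-phenylene bis(2,2-dimethylpropanoate)
Product: 22 3-[5-({2-[2,4-dihydroxy-5-(2-methylbut-3-en-2-yl)phenyl]-6-(methoxymethoxy)-1-benzofuran-3-yl}methyl)-2,4-bis(methoxymethoxy)phenyl]-7-(methoxymethoxy)-6-(2-methylbut-3-en-2-yl)-2H-chromen-2-one
Conditions: NaOMe (2.5 equiv), MeOH–THF, 0 °C → rt; then AcOH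
Reagents that add atoms: none
Why: Base methanolysis of the two aryl pivalates, to which MOM ethers are inert, and any coumarin opened to the (Z)-2-hydroxycinnamate ester should reclose on acidification and in step 17.

Step 17
Reactants: 22 3-[5-({2-[2,4-dihydroxy-5-(2-methylbut-3-en-2-yl)phenyl]-6-(methoxymethoxy)-1-benzofuran-3-yl}methyl)-2,4-bis(methoxymethoxy)phenyl]-7-(methoxymethoxy)-6-(2-methylbut-3-en-2-yl)-2H-chromen-2-one
Product: 23 3-[5-({2-[2,4-dihydroxy-5-(2-methylbut-3-en-2-yl)phenyl]-6-hydroxy-1-benzofuran-3-yl}methyl)-2,4-dihydroxyphenyl]-7-hydroxy-6-(2-methylbut-3-en-2-yl)-2H-chromen-2-one (CNP0380243.0)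
Conditions: HCl (1.25 M in MeOH), THF, rt → 40 °C
Reagents that add atoms: none
Why: Acid-catalysed acetal exchange removes the four MOM groups as dimethoxymethane, so that no free formaldehyde meets the resorcinol rings, and the 1,1-dimethylallyl groups should survive because protonation would give only a secondary cation.

**Compound list**

1 | 5-bromo-2,4-dihydroxybenzaldehyde | O=Cc1cc(Br)c(O)cc1O | starting material
2 | 5-bromo-2,4-bis(methoxymethoxy)benzaldehyde | O=Cc1cc(Br)c(OCOC)cc1OCOC | intermediate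
3 | 1-bromo-5-(dimethoxymethyl)-2,4-bis(methoxymethoxy)benzene | COC(OC)c1cc(Br)c(OCOC)cc1OCOC | intermediate
4 | prenylboronic acid pinacol ester | CC(C)=CCB1OC(C)(C)C(C)(C)O1 | starting material
5 | 1-(dimethoxymethyl)-2,4-bis(methoxymethoxy)-5-(2-methylbut-3-en-2-yl)benzene (not isolated) | COC(OC)c1cc(C(C)(C)C=C)c(OCOC)cc1OCOC | intermediate
6 | 2,4-bis(methoxymethoxy)-5-(2-methylbut-3-en-2-yl)benzaldehyde | C=CC(C)(C)c1cc(C=O)c(OCOC)cc1OCOC | intermediate
7 | 1-ethynyl-2,4-bis(methoxymethoxy)-5-(2-methylbut-3-en-2-yl)benzene | C=CC(C)(C)c1cc(C#C)c(OCOC)cc1OCOC | intermediate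
8 | 4-ethynyl-6-(2-methylbut-3-en-2-yl)benzene-1,3-diol | C=CC(C)(C)c1cc(C#C)c(O)cc1O | intermediate
9 | 4-ethynyl-6-(2-methylbut-3-en-2-yl)-1,3-phenylene bis(2,2-dimethylpropanoate) | C=CC(C)(C)c1cc(C#C)c(OC(=O)C(C)(C)C)cc1OC(=O)C(C)(C)C | intermediate
10 | 2-hydroxy-4-(methoxymethoxy)-5-(2-methylbut-3-en-2-yl)benzaldehyde | C=CC(C)(C)c1cc(C=O)c(O)cc1OCOC | intermediate
11 | ethyl 2-[5-(dimethoxymethyl)-2,4-bis(methoxymethoxy)phenyl]acetate (not isolated) | CCOC(=O)Cc1cc(C(OC)OC)c(OCOC)cc1OCOC | intermediate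
12 | ethyl 2-[5-formyl-2,4-bis(methoxymethoxy)phenyl]acetate | CCOC(=O)Cc1cc(C=O)c(OCOC)cc1OCOC | intermediate
13 | 2-[5-formyl-2,4-bis(methoxymethoxy)phenyl]acetic acid | O=C(O)Cc1cc(C=O)c(OCOC)cc1OCOC | intermediate
14 | 2-formyl-5-(methoxymethoxy)-4-(2-methylbut-3-en-2-yl)phenyl 2-[5-formyl-2,4-bis(methoxymethoxy)phenyl]acetate (not isolated) | C=CC(C)(C)c1cc(C=O)c(OC(=O)Cc2cc(C=O)c(OCOC)cc2OCOC)cc1OCOC | intermediate
15 | 2,4-bis(methoxymethoxy)-5-[7-(methoxymethoxy)-6-(2-methylbut-3-en-2-yl)-2-oxo-2H-chromen-3-yl]benzaldehyde | O=Cc1cc(-c2cc3cc(C(C)(C)C=C)c(OCOC)cc3oc2=O)c(OCOC)cc1OCOC | intermediate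
16 | 3-[5-(hydroxymethyl)-2,4-bis(methoxymethoxy)phenyl]-7-(methoxymethoxy)-6-(2-methylbut-3-en-2-yl)-2H-chromen-2-one | OCc1cc(-c2cc3cc(C(C)(C)C=C)c(OCOC)cc3oc2=O)c(OCOC)cc1OCOC | intermediate
17 | 4-bromoresorcinol (4-bromobenzene-1,3-diol) | Oc1ccc(Br)c(O)c1 | starting material
18 | 2-bromo-5-(methoxymethoxy)phenol | COCOc1ccc(Br)c(O)c1 | intermediate
19 | 3-[5-{[2-bromo-5-(methoxymethoxy)phenoxy]methyl}-2,4-bis(methoxymethoxy)phenyl]-7-(methoxymethoxy)-6-(2-methylbut-3-en-2-yl)-2H-chromen-2-one | COCOc1ccc(Br)c(OCc2cc(-c3cc4cc(C(C)(C)C=C)c(OCOC)cc4oc3=O)c(OCOC)cc2OCOC)c1 | intermediate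
20 | 4-{[2-({2,4-bis(methoxymethoxy)-5-[7-(methoxymethoxy)-6-(2-methylbut-3-en-2-yl)-2-oxo-2H-chromen-3-yl]phenyl}methoxy)-4-(methoxymethoxy)phenyl]ethynyl}-6-(2-methylbut-3-en-2-yl)-1,3-phenylene bis(2,2-dimethylpropanoate) | C=CC(C)(C)c1cc(C#Cc2ccc(OCOC)cc2OCc2cc(-c3cc4cc(C(C)(C)C=C)c(OCOC)cc4oc3=O)c(OCOC)cc2OCOC)c(OC(=O)C(C)(C)C)cc1OC(=O)C(C)(C)C | intermediate
21 | 4-[3-({2,4-bis(methoxymethoxy)-5-[7-(methoxymethoxy)-6-(2-methylbut-3-en-2-yl)-2-oxo-2H-chromen-3-yl]phenyl}methyl)-6-(methoxymethoxy)-1-benzofuran-2-yl]-6-(2-methylbut-3-en-2-yl)-1,3-phenylene bis(2,2-dimethylpropanoate) | C=CC(C)(C)c1cc(-c2oc3cc(OCOC)ccc3c2Cc2cc(-c3cc4cc(C(C)(C)C=C)c(OCOC)cc4oc3=O)c(OCOC)cc2OCOC)c(OC(=O)C(C)(C)C)cc1OC(=O)C(C)(C)C | intermediate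
22 | 3-[5-({2-[2,4-dihydroxy-5-(2-methylbut-3-en-2-yl)phenyl]-6-(methoxymethoxy)-1-benzofuran-3-yl}methyl)-2,4-bis(methoxymethoxy)phenyl]-7-(methoxymethoxy)-6-(2-methylbut-3-en-2-yl)-2H-chromen-2-one | C=CC(C)(C)c1cc(-c2oc3cc(OCOC)ccc3c2Cc2cc(-c3cc4cc(C(C)(C)C=C)c(OCOC)cc4oc3=O)c(OCOC)cc2OCOC)c(O)cc1O | intermediate
23 | 3-[5-({2-[2,4-dihydroxy-5-(2-methylbut-3-en-2-yl)phenyl]-6-hydroxy-1-benzofuran-3-yl}methyl)-2,4-dihydroxyphenyl]-7-hydroxy-6-(2-methylbut-3-en-2-yl)-2H-chromen-2-one (CNP0380243.0) | C=CC(C)(C)c1cc(-c2oc3cc(O)ccc3c2Cc2cc(-c3cc4cc(C(C)(C)C=C)c(O)cc4oc3=O)c(O)cc2O)c(O)cc1O | target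

**Step count and risks**

Total step count: 17.
Longest linear sequence: 11 steps (1 → 2 → 3 → 6 → 10 → 15 → 16 → 19 → 20 → 21 → 22 → 23; the branch through 12 and 13 is equally long).

Steps most likely to fail:

1. Step 15. After the furan ring closes, the benzyl cation may escape the ion pair, so that protodemetallation leaves C3 unsubstituted and the cation alkylates other electron-rich positions or triggers MOM loss. The two vinyl groups may also hold back the catalyst. The fallback sets out from 9 and 18, uses 16 and returns at 21. Sonogashira coupling of 9 with the free bromophenol 18 (PdCl2(PhCN)2, P(t-Bu)3·HBF4, CuI, i-Pr2NH, dioxane, 60 °C) should give the alkynylphenol 4-{[2-hydroxy-4-(methoxymethoxy)phenyl]ethynyl}-6-(2-methylbut-3-en-2-yl)-1,3-phenylene bis(2,2-dimethylpropanoate) F1. Under the same copper and amine conditions this should cyclise by 5-endo-dig hydroalkoxylation to the benzofuran 4-[6-(methoxymethoxy)-1-benzofuran-2-yl]-6-(2-methylbut-3-en-2-yl)-1,3-phenylene bis(2,2-dimethylpropanoate) F2. Friedel–Crafts benzylation of F2 at its nucleophilic C3 with benzyl alcohol 16 (Sc(OTf)3, 5 mol %, MeNO2–CH2Cl2, 0 °C) should then form the C3–CH2 bond and give 21.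

2. Step 3. The allylpalladium intermediate may isomerise before reductive elimination, which would erode γ-selectivity and give the linear prenyl isomer, and coupling next to the ortho MOM ether may be slow. The fallback sets out from 3 and returns at 5. Palladium-catalysed α-arylation of isobutyraldehyde with 3 (Pd(OAc)2, bulky electron-rich phosphine, Cs2CO3, dioxane, 80 °C) should give 2-[5-(dimethoxymethyl)-2,4-bis(methoxymethoxy)phenyl]-2-methylpropanal F3, in which the quaternary carbon is fixed without any allyl intermediate. Wittig methylenation (Ph3P=CH2, THF, 0 °C) should then give acetal 5, which is hydrolysed to 6 as in step 3.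

3. Step 10. Acylation of the hydrogen-bonded phenol of 10 may be slow, and the ester enolate may attack the formyl group of the acid part in another molecule, which would give oligomers. The fallback sets out from 12 and returns at 19; it removes that second aldehyde before the condensation and makes steps 9, 11 and 13 unnecessary. NaBH4 reduction of 12 should give ethyl 2-[5-(hydroxymethyl)-2,4-bis(methoxymethoxy)phenyl]acetate F4. Mitsunobu etherification with 18 should give ethyl 2-[5-{[2-bromo-5-(methoxymethoxy)phenoxy]methyl}-2,4-bis(methoxymethoxy)phenyl]acetate F5. LiOH should give 2-[5-{[2-bromo-5-(methoxymethoxy)phenoxy]methyl}-2,4-bis(methoxymethoxy)phenyl]acetic acid F6. DCC/DMAP esterification with 10 should give 2-formyl-5-(methoxymethoxy)-4-(2-methylbut-3-en-2-yl)phenyl 2-[5-{[2-bromo-5-(methoxymethoxy)phenoxy]methyl}-2,4-bis(methoxymethoxy)phenyl]acetate F7, which with DBU should close the coumarin ring and deliver 19.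

Further compounds
F1 | step 15 | 4-{[2-hydroxy-4-(methoxymethoxy)phenyl]ethynyl}-6-(2-methylbut-3-en-2-yl)-1,3-phenylene bis(2,2-dimethylpropanoate) | C=CC(C)(C)c1cc(C#Cc2ccc(OCOC)cc2O)c(OC(=O)C(C)(C)C)cc1OC(=O)C(C)(C)C
F2 | step 15 | 4-[6-(methoxymethoxy)-1-benzofuran-2-yl]-6-(2-methylbut-3-en-2-yl)-1,3-phenylene bis(2,2-dimethylpropanoate) | C=CC(C)(C)c1cc(-c2cc3ccc(OCOC)cc3o2)c(OC(=O)C(C)(C)C)cc1OC(=O)C(C)(C)C
F3 | step 3 | 2-[5-(dimethoxymethyl)-2,4-bis(methoxymethoxy)phenyl]-2-methylpropanal | COC(OC)c1cc(C(C)(C)C=O)c(OCOC)cc1OCOC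
F4 | step 10 | ethyl 2-[5-(hydroxymethyl)-2,4-bis(methoxymethoxy)phenyl]acetate | CCOC(=O)Cc1cc(CO)c(OCOC)cc1OCOC
F5 | step 10 | ethyl 2-[5-{[2-bromo-5-(methoxymethoxy)phenoxy]methyl}-2,4-bis(methoxymethoxy)phenyl]acetate | CCOC(=O)Cc1cc(COc2cc(OCOC)ccc2Br)c(OCOC)cc1OCOC
F6 | step 10 | 2-[5-{[2-bromo-5-(methoxymethoxy)phenoxy]methyl}-2,4-bis(methoxymethoxy)phenyl]acetic acid | O=C(O)Cc1cc(COc2cc(OCOC)ccc2Br)c(OCOC)cc1OCOC
F7 | step 10 | 2-formyl-5-(methoxymethoxy)-4-(2-methylbut-3-en-2-yl)phenyl 2-[5-{[2-bromo-5-(methoxymethoxy)phenoxy]methyl}-2,4-bis(methoxymethoxy)phenyl]acetate | C=CC(C)(C)c1cc(C=O)c(OC(=O)Cc2cc(COc3cc(OCOC)ccc3Br)c(OCOC)cc2OCOC)cc1OCOC
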